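Locants: the liquiritigenin half is unprimed (C2, C3, C4, O1, O7), the naringenin half double-primed (C2'', C3'', O5'', O7''); ring B is the 4-hydroxyphenyl ring on C2 or C2''.

## Analysis of the target

- Target 26 is a 3,3''-linked biflavanone: a 7-hydroxy-2-(4-hydroxyphenyl)chroman-4-one joined through C3 to C3'' of a 5'',7''-dihydroxy-2''-(4-hydroxyphenyl)chroman-4-one.
- The single C3–C3'' σ bond is the only link, so the four stereocentres C2–C3–C3''–C2'' form one contiguous chain, two in each ring C.
- The configuration is (2S,3R,2''S,3''R). In each ring C the aryl group at C2 and the carbon substituent at C3 are trans (H2 and H3 anti). Both halves have the same sense, so the core is C2-symmetric apart from the 5''-hydroxyl.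
- Sensitive points are the C3 and C3'' hydrogens (α to ketones, epimerisable), the O1–C2 and O1''–C2'' bonds (benzylic ethers para to a phenol, which open under strong acid, base or Lewis acid and put C2 at risk), and five oxidisable phenols.
- The synthesis is hard for three reasons: the bond between two tertiary carbons must be made with control of both centres, two halves that differ by one hydroxyl must be told apart, and the end game must not reopen ring C.
- The plan rests on one feature. C2 and C2'' are benzylic carbons para to the ring B hydroxyls, and each ends a five-bond path C2–C3–C4–C4a–C8a–O1 from the ortho-phenol oxygen of its aryl ketone. With both O1–C2 bonds opened, the molecule is an (S,S)-2,3-bis(4-hydroxybenzyl)-1,4-diaryl-1,4-diketone, a dimer of two dihydrochalcones.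

## Retrosynthetic reasoning

**26 from 25.** The three O–benzyl bonds at O7, O5'' and O7'' are cut. Benzyl is chosen over methyl for these spectator groups. A Lewis acid strong enough to dealkylate an aryl methyl ether para to a ketone would attack the more labile benzylic O1–C2 ethers first and reopen ring C. Hydrogenolysis is neutral. The forward step must remove three benzyl groups without touching the ketones or the cyclic benzylic ethers.

**25 from 21 (key disconnection).** The O1–C2 and O1''–C2'' bonds are cut. These are C–O bonds to benzylic carbons para to a free phenol, the positions a quinone oxidant converts into electrophiles. The cut removes both rings C and two of the four stereocentres. It leaves open-chain diketone 21, whose two remaining centres are those of a 2,3-dibenzylsuccinic acid. Cutting C3–C3'' or a C2–aryl bond instead would require C–C bond formation on an assembled flavanoid. The forward reaction has to oxidise two ArCH2 groups in the presence of benzyl ethers and acylated rings A. It must close two six-membered rings faster than the quinone methides tautomerise, and place each new aryl group trans to C3 or C3''.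

**21 from 20.** Four O–C bonds are cut: the benzyl groups on the two ketone-ortho oxygens that become O1 and O1'', and the two methoxymethyl groups on rings B. These four oxygens must be freed together while O7, O5'' and O7'' stay protected. A chelating Lewis acid dealkylates an ether ortho to a ketone and cleaves acetals, but spares benzyl ethers para to a complexed carbonyl. For this reason rings B carry acetals and rings A carry benzyl ethers.

**20 from 16 and 19.** The aryl–acyl bond C4–C4a of the unprimed half is cut. The acyl partner is N-methoxy-N-methylamide 16 and the aryl partner is Grignard reagent 19, made from bromide 18. An electrophilic aromatic acylation was rejected here. An activated acyl group carrying 4-alkoxybenzyl groups on its α- and β-carbons can cyclise onto those rings to five- or six-membered benzo-fused ketones. The Lewis acid would also enolise the α-centres and strip benzyl ethers.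

**16 from 15, and 15 from 11 and 14.** The aryl–acyl bond C4''–C4a'' is cut back to anhydride 11 and aryllithium 14, made from bromide 13. The two carbonyls of 11 are homotopic through its C2 axis, so the first aryl addition cannot give regioisomers and differentiates the two carboxyl groups in the same step. The hindered 2,4,6-trioxygenated aryl group goes on first, so that the first ketone is shielded when the second nucleophile is used.

**11 from 10, 10 from 8, and 8 from two molecules of 6.** After two functional-group changes the C3–C3'' bond is cut. It is formed by oxidative homocoupling of enolate 7. Both stereocentres arise in one bond-forming event from two identical halves on simple material. Auxiliary 4 with the R configuration directs each enolate to the face that gives the S,S dimer.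

**Fragments.** Imide 6 comes from acid 3 and auxiliary 4, and acid 3 from phenol acid 1 by O-protection. Bromide 13 comes from triether 12 by bromination. Bromide 18 comes from bromoresorcinol 17 by benzylation.

## Alternatives that were turned down

**Alternative 1: photochemical diene closure and oxidative unzipping.**
- Disconnection: the C3–C3'' bond together with both C4 carbonyls, which are traced back to a C4=C4'' alkene. The precursor is diene A1, two 2H-chromenes joined C4–C4''.
- Forward key step: irradiation of A1 should cause a 4π-electrocyclisation to cyclobutene A2, forming C3–C3''. Cleavage of the C4=C4'' double bond then releases both ketones.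
- For it: the hindered C3–C3'' bond is made intramolecularly between two complete halves. C2 and C2'' could come from established enantioselective flavanone chemistry. On convergence it is stronger than the chosen route.
- Against it:
  - 2-Aryl-2H-chromenes are photochromic. Light opens the O1–C2 bond in a 6π-electrocyclic reaction, which competes with the closure and erodes C2 and C2''.
  - Disrotatory closure places H3 and H3'' on the same face of the cyclobutene, whereas the target needs the C2-symmetric sense. The unprimed half from A2 would therefore be 2,3-cis and need a later epimerisation at C3.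
  - The tetrasubstituted alkene of A2 must be cleaved next to electron-rich arenes, and five acetals are removed at the end.
- Comparison: the chosen route gives up the late convergence. In return it makes C3–C3'' first, under auxiliary control, with the correct relative configuration, and leaves only two C–O closures for the late stage.

**Alternative 2: rhodium carbene insertion into a benzylic ether C–H bond.**
- Disconnection: the C2–C3 bond of the unprimed half.
- Forward key step: Rh2(PTTL)4, dirhodium tetrakis(N-phthaloyl-tert-leucinate) of the appropriate handedness, decomposes diazo ketone A3. The carbene carbon C3 inserts into the benzylic C–H of the ortho 4-methoxybenzyl ether and gives A4.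
- For it: absolute configuration at C2 and C3 would come from a catalyst and not from a stoichiometric auxiliary. On that point it is stronger than the chosen route. The chromone in A4 is a compact masked second half.
- Against it:
  - The carbene carbon and O1 are 1,5-related. Oxonium ylide formation followed by a Stevens shift of the benzyl group to carbon is a typical outcome for such ortho-alkoxyaryl diazo ketones, and it competes with the 1,6-insertion needed.
  - After A4, the C2'' aryl group and both C2'' and C3'' are still missing. They would need a conjugate arylation of a 3-substituted chromone under substrate control.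
  - Five methyl ethers would have to be removed with a strong Lewis acid, which endangers ring C.
- Comparison: the chosen route sets C3 and C3'' early and reliably, needs no late C–C bond formation, and ends with a neutral deprotection.

**Alternative 3: twofold enantioselective conjugate arylation of a 3,3'-bichromone.**
- Disconnection: both C2–aryl bonds.
- Forward key step: Pd(O2CCF3)2 with a chiral tert-butyl pyridine–oxazoline ligand adds two molecules of boronic acid A6 to C2 and C2'' of bichromone A5. Protonation at C3 and C3'' gives A7.
- For it: it is the shortest and most convergent plan. A5 is flat and achiral, the catalyst sets C2 and C2'', C3 and C3'' can settle trans by equilibration, and the benzyl ethers leave by hydrogenolysis. On step economy and on catalytic use of chirality it is clearly stronger than the chosen route.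
- Against it:
  - This conjugate arylation is established for chromones without a C3 substituent. In A5 each acceptor carries a bulky C3 substituent, and the 5''-alkoxy group further lowers its electrophilicity.
  - After the first addition the C3–H is part of a vinylogous 1,3-dicarbonyl and can enolise.
  - The second addition is a case of double stereodifferentiation. Mono-adducts and C2 epimers would be hard to separate.
- Comparison: the chosen route fixes the stereochemical information on small intermediates by a dependable auxiliary reaction. Its two late bonds are intramolecular C–O bonds whose formation is reversible towards the favoured trans isomers.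

Key step: step 12

Assumption: compounds 1, 4, 12 and 17 are taken as purchasable; in step 12 the two arms react one after the other, and 22–24 are drawn for the unprimed arm reacting first, which does not affect the product.

## Route

Step 1
Reactants: 1 3-(4-hydroxyphenyl)propanoic acid
Product: 3 3-[4-(methoxymethoxy)phenyl]propanoic acid, via methoxymethyl ester 2 (not isolated)
Conditions: MOMCl (2.5 equiv), iPr2NEt, CH2Cl2, 0 °C → rt; then LiOH, THF/H2O, rt; cold 1 M HCl to pH 4
Reagents that add atoms: chloromethyl methyl ether, COCCl; lithium hydroxide, [Li+].[OH-]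
Why: Williamson-type O-alkylation of phenol and carboxylate by the α-chloro ether, then saponification of the labile acetal ester only; the aryl acetal is base-stable and should survive the brief, cold, mildly acidic work-up.

Step 2
Reactants: 3 3-[4-(methoxymethoxy)phenyl]propanoic acid; 4 (R)-4-isopropyl-2-oxazolidinone
Product: 6 (R)-4-isopropyl-3-{3-[4-(methoxymethoxy)phenyl]propanoyl}oxazolidin-2-one, via mixed pivalic anhydride 5 (not isolated)
Conditions: PivCl, Et3N, THF, −20 °C; then LiCl, 4, −20 °C → rt
Reagents that add atoms: none
Why: N-acylation of the oxazolidinone through a mixed anhydride; attack occurs at the unhindered acyl group, and LiCl with Et3N provides the nucleophilic imidate without a strong base.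

Step 3
Reactants: 6 (R)-4-isopropyl-3-{3-[4-(methoxymethoxy)phenyl]propanoyl}oxazolidin-2-one (2 equiv)
Product: 8 (2S,3S)-1,4-bis[(R)-4-isopropyl-2-oxooxazolidin-3-yl]-2,3-bis[4-(methoxymethoxy)benzyl]butane-1,4-dione, via lithium Z-enolate 7 (not isolated)
Conditions: lithium diisopropylamide (1.05 equiv), THF, −78 °C; then PhI(OAc)2 (0.55 equiv), −78 → 0 °C
Reagents that add atoms: none
Why: Oxidative homocoupling of an imide enolate: the chelated Z-enolate 7 is oxidised by the trivalent iodine reagent and the two α-carbons are joined. Each enolate reacts on the face away from the isopropyl group, the same sense as in alkylations of this auxiliary, so the R auxiliary should give the S,S dimer, in line with the known behaviour of 3-arylpropanoyl oxazolidinones.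

Step 4
Reactants: 8 (2S,3S)-1,4-bis[(R)-4-isopropyl-2-oxooxazolidin-3-yl]-2,3-bis[4-(methoxymethoxy)benzyl]butane-1,4-dione
Product: 10 (2S,3S)-2,3-bis[4-(methoxymethoxy)benzyl]butanedioic acid, via diperoxy acid 9 (not isolated)
Conditions: LiOH, H2O2 (30% aq), THF/H2O, 0 °C → rt; then Na2SO3 (aq); 1 M HCl to pH 3
Reagents that add atoms: hydrogen peroxide, OO
Why: Hydroperoxide cleavage of the N-acyl oxazolidinone: the weakly basic, strongly nucleophilic LiOOH attacks the exocyclic carbonyl without deprotonating the α-centres, and sulfite reduces peracid 9; auxiliary 4 is recovered.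

Step 5
Reactants: 10 (2S,3S)-2,3-bis[4-(methoxymethoxy)benzyl]butanedioic acid
Product: 11 (3S,4S)-3,4-bis[4-(methoxymethoxy)benzyl]oxolane-2,5-dione
Conditions: DCC, CH2Cl2, 0 °C → rt; filtration
Reagents that add atoms: none
Why: Carbodiimide dehydration of a 1,4-diacid to the five-membered cyclic anhydride under neutral, non-epimerising conditions; the trans anhydride keeps the C2 axis, so its carbonyls are equivalent.

Step 6
Reactants: 12 1,3,5-tris(benzyloxy)benzene
Product: 13 1,3,5-tris(benzyloxy)-2-bromobenzene
Conditions: NBS (1.0 equiv), CH2Cl2, −20 → 0 °C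
Reagents that add atoms: N-bromosuccinimide, O=C1CCC(=O)N1Br
Why: Electrophilic aromatic bromination of a phloroglucinol triether; the three ring positions are equivalent and one equivalent at low temperature should stop at the monobromide.

Step 7
Reactants: 13 1,3,5-tris(benzyloxy)-2-bromobenzene; 11 (3S,4S)-3,4-bis[4-(methoxymethoxy)benzyl]oxolane-2,5-dione
Product: 15 (2S,3S)-2,3-bis[4-(methoxymethoxy)benzyl]-4-oxo-4-[2,4,6-tris(benzyloxy)phenyl]butanoic acid, via aryllithium 14 (not isolated)
Conditions: 13, n-BuLi, THF, −78 °C; cannulated into 11, THF, −78 → −40 °C; aq NH4Cl, then dilute HCl to pH 4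
Reagents that add atoms: none
Why: Bromine–lithium exchange followed by nucleophilic ring-opening of the cyclic anhydride; the carboxylate set free is inert, and the new ketone, flanked by two ortho-benzyloxy groups, resists a second addition. Because the carbonyls of 11 are homotopic only one keto acid can form, and no stereocentre is touched.

Step 8
Reactants: 15 (2S,3S)-2,3-bis[4-(methoxymethoxy)benzyl]-4-oxo-4-[2,4,6-tris(benzyloxy)phenyl]butanoic acid
Product: 16 (2S,3S)-N-methoxy-N-methyl-2,3-bis[4-(methoxymethoxy)benzyl]-4-oxo-4-[2,4,6-tris(benzyloxy)phenyl]butanamide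
Conditions: MeNHOMe·HCl, EDC·HCl, HOBt, N-methylmorpholine, CH2Cl2, 0 °C → rt
Reagents that add atoms: N,O-dimethylhydroxylamine hydrochloride, CNOC.Cl
Why: Carbodiimide/hydroxybenzotriazole amide coupling; the active ester limits α-epimerisation, and the amine base is too weak to enolise the hindered ketone.

Step 9
Reactants: 17 4-bromobenzene-1,3-diol
Product: 18 2,4-bis(benzyloxy)-1-bromobenzene
Conditions: BnBr (2.2 equiv), K2CO3, DMF, 50 °C
Reagents that add atoms: benzyl bromide, BrCc1ccccc1
Why: Twofold Williamson ether synthesis on a resorcinol.

Step 10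
Reactants: 18 2,4-bis(benzyloxy)-1-bromobenzene; 16 (2S,3S)-N-methoxy-N-methyl-2,3-bis[4-(methoxymethoxy)benzyl]-4-oxo-4-[2,4,6-tris(benzyloxy)phenyl]butanamide
Product: 20 (2S,3S)-1-[2,4-bis(benzyloxy)phenyl]-2,3-bis[4-(methoxymethoxy)benzyl]-4-[2,4,6-tris(benzyloxy)phenyl]butane-1,4-dione, via aryl Grignard reagent 19 (not isolated)
Conditions: 18, Mg, BrCH2CH2Br (cat.), THF, 45 °C; then 16, THF, −20 → 0 °C; aq NH4Cl
Reagents that add atoms: none
Why: Weinreb ketone synthesis: the aryl Grignard reagent adds once to the N-methoxy-N-methylamide and the magnesium chelate collapses only on work-up. The existing ketone is shielded by its 2,6-bis(benzyloxy)aryl group, and the less basic magnesium reagent is chosen to avoid enolising it.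

Step 11
Reactants: 20 (2S,3S)-1-[2,4-bis(benzyloxy)phenyl]-2,3-bis[4-(methoxymethoxy)benzyl]-4-[2,4,6-tris(benzyloxy)phenyl]butane-1,4-dione
Product: 21 (2S,3S)-1-[4-(benzyloxy)-2-hydroxyphenyl]-4-[4,6-bis(benzyloxy)-2-hydroxyphenyl]-2,3-bis(4-hydroxybenzyl)butane-1,4-dione
Conditions: BCl3 (1 M in CH2Cl2, 6 equiv), CH2Cl2, −78 °C; MeOH, −78 °C → rt
Reagents that add atoms: none
Why: Chelation-controlled Lewis-acid dealkylation: boron bound to each ketone oxygen delivers chloride only to the benzyl group on the ortho oxygen, and the same reagent cleaves the two acetals on rings B, completed by the HCl/MeOH formed on quenching. The benzyl ethers para to the complexed carbonyls (O7, O7'') and the second ortho ether (O5''), which is no longer chelated, should survive at −78 °C.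

Step 12
Reactants: 21 (2S,3S)-1-[4-(benzyloxy)-2-hydroxyphenyl]-4-[4,6-bis(benzyloxy)-2-hydroxyphenyl]-2,3-bis(4-hydroxybenzyl)butane-1,4-dione
Product: 25 (2S,3R)-7-(benzyloxy)-3-[(2S,3R)-5,7-bis(benzyloxy)-2-(4-hydroxyphenyl)-4-oxochroman-3-yl]-2-(4-hydroxyphenyl)chroman-4-one, via first quinone methide 22 (not isolated), via monocyclised flavanone 23 (not isolated), via second quinone methide 24 (not isolated)
Conditions: DDQ (2.2 equiv), 4 Å molecular sieves, 1,4-dioxane, rt, dark
Reagents that add atoms: none
Why: DDQ removes hydride from each ArCH2 group para to a free phenol, and loss of the phenolic proton gives the neutral para-quinone methide (22, then 24), the reaction class being the quinone dehydrogenation of 4-alkylphenols. The hydrogen-bonded ortho-phenol of the neighbouring aryl ketone then adds to the exocyclic carbon in a 1,6-addition that restores the aromaticity of ring B; this closes ring C of the unprimed half in a 6-exo-trig mode (23), and the same sequence on the second arm closes ring C of the double-primed half, again 6-exo-trig. The closest known reaction types are the quinone-mediated oxidative cyclisation of 2'-hydroxydihydrochalcones to flavanones and the trapping of para-quinone methides by tethered oxygen nucleophiles. C2 is controlled by C3: allylic 1,3-strain keeps the C3–H bond in the plane of the quinone methide, and O1, tethered through C4, attacks the face that leaves the aryl group trans to C3''; C2'' is set in the same way by C3''. The trans-diequatorial arrangement is also the thermodynamically preferred one, and closure is reversible through the quinone methide in the presence of the acidic hydroquinone by-product, so a kinetic cis fraction should drift to trans. The step needs oxidation at the ring B benzylic positions and not at the benzyl ethers or rings A, which the free para-hydroxyl groups secure, because benzyl ethers on acylated rings are poor hydride donors. It needs ring closure to outrun tautomerisation of the quinone methide to a chalcone, which would erase C3 or C3''; the six-membered intramolecular trajectory and the absence of base secure this. It must not oxidise the new flavanone C2–H bonds, which is addressed by using two equivalents of oxidant at ambient temperature.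

Step 13
Reactants: 25 (2S,3R)-7-(benzyloxy)-3-[(2S,3R)-5,7-bis(benzyloxy)-2-(4-hydroxyphenyl)-4-oxochroman-3-yl]-2-(4-hydroxyphenyl)chroman-4-one
Product: 26 (2S,3R)-3-[(2S,3R)-5,7-dihydroxy-2-(4-hydroxyphenyl)-4-oxochroman-3-yl]-7-hydroxy-2-(4-hydroxyphenyl)chroman-4-one
Conditions: H2 (1 atm), Pd/C (10%), EtOAc/THF, rt
Reagents that add atoms: none
Why: Hydrogenolysis of three aryl benzyl ethers under neutral conditions; no acid or base reaches C3, C3'' or the O1–C2 bonds, and the aryl ketones and the cyclic benzylic ethers of ring C are normally retained under such mild conditions.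

## Compound list

1 | 3-(4-hydroxyphenyl)propanoic acid | OC(=O)CCc1ccc(O)cc1 | starting material
2 | methoxymethyl 3-[4-(methoxymethoxy)phenyl]propanoate | COCOC(=O)CCc1ccc(OCOC)cc1 | intermediate (not isolated)
3 | 3-[4-(methoxymethoxy)phenyl]propanoic acid | COCOc1ccc(CCC(=O)O)cc1 | intermediate
4 | (R)-4-isopropyl-2-oxazolidinone | CC(C)[C@@H]1COC(=O)N1 | starting material
5 | 3-[4-(methoxymethoxy)phenyl]propanoic pivalic anhydride | COCOc1ccc(CCC(=O)OC(=O)C(C)(C)C)cc1 | intermediate (not isolated)
6 | (R)-4-isopropyl-3-{3-[4-(methoxymethoxy)phenyl]propanoyl}oxazolidin-2-one | COCOc1ccc(CCC(=O)N2[C@H](C(C)C)COC2=O)cc1 | intermediate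
7 | lithium (Z)-enolate of 6 | [Li]O/C(=C\Cc1ccc(OCOC)cc1)N1[C@H](C(C)C)COC1=O | intermediate (not isolated)
8 | (2S,3S)-1,4-bis[(R)-4-isopropyl-2-oxooxazolidin-3-yl]-2,3-bis[4-(methoxymethoxy)benzyl]butane-1,4-dione | O=C(N1[C@H](C(C)C)COC1=O)[C@@H](Cc1ccc(OCOC)cc1)[C@H](Cc1ccc(OCOC)cc1)C(=O)N1[C@H](C(C)C)COC1=O | intermediate
9 | (2S,3S)-2,3-bis[4-(methoxymethoxy)benzyl]butanediperoxoic acid | OOC(=O)[C@@H](Cc1ccc(OCOC)cc1)[C@H](Cc1ccc(OCOC)cc1)C(=O)OO | intermediate (not isolated)
10 | (2S,3S)-2,3-bis[4-(methoxymethoxy)benzyl]butanedioic acid | OC(=O)[C@@H](Cc1ccc(OCOC)cc1)[C@H](Cc1ccc(OCOC)cc1)C(=O)O | intermediate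
11 | (3S,4S)-3,4-bis[4-(methoxymethoxy)benzyl]oxolane-2,5-dione | O=C1OC(=O)[C@@H](Cc2ccc(OCOC)cc2)[C@@H]1Cc1ccc(OCOC)cc1 | intermediate
12 | 1,3,5-tris(benzyloxy)benzene | c1(OCc2ccccc2)cc(OCc2ccccc2)cc(OCc2ccccc2)c1 | starting material
13 | 1,3,5-tris(benzyloxy)-2-bromobenzene | Brc1c(OCc2ccccc2)cc(OCc2ccccc2)cc1OCc1ccccc1 | intermediate
14 | [2,4,6-tris(benzyloxy)phenyl]lithium | [Li]c1c(OCc2ccccc2)cc(OCc2ccccc2)cc1OCc1ccccc1 | intermediate (not isolated)
15 | (2S,3S)-2,3-bis[4-(methoxymethoxy)benzyl]-4-oxo-4-[2,4,6-tris(benzyloxy)phenyl]butanoic acid | OC(=O)[C@@H](Cc1ccc(OCOC)cc1)[C@H](Cc1ccc(OCOC)cc1)C(=O)c1c(OCc2ccccc2)cc(OCc2ccccc2)cc1OCc1ccccc1 | intermediate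
16 | (2S,3S)-N-methoxy-N-methyl-2,3-bis[4-(methoxymethoxy)benzyl]-4-oxo-4-[2,4,6-tris(benzyloxy)phenyl]butanamide | CON(C)C(=O)[C@@H](Cc1ccc(OCOC)cc1)[C@H](Cc1ccc(OCOC)cc1)C(=O)c1c(OCc2ccccc2)cc(OCc2ccccc2)cc1OCc1ccccc1 | intermediate
17 | 4-bromobenzene-1,3-diol | Oc1ccc(Br)c(O)c1 | starting material
18 | 2,4-bis(benzyloxy)-1-bromobenzene | Brc1ccc(OCc2ccccc2)cc1OCc1ccccc1 | intermediate
19 | [2,4-bis(benzyloxy)phenyl]magnesium bromide | Br[Mg]c1ccc(OCc2ccccc2)cc1OCc1ccccc1 | intermediate (not isolated)
20 | (2S,3S)-1-[2,4-bis(benzyloxy)phenyl]-2,3-bis[4-(methoxymethoxy)benzyl]-4-[2,4,6-tris(benzyloxy)phenyl]butane-1,4-dione | O=C(c1ccc(OCc2ccccc2)cc1OCc1ccccc1)[C@@H](Cc1ccc(OCOC)cc1)[C@H](Cc1ccc(OCOC)cc1)C(=O)c1c(OCc2ccccc2)cc(OCc2ccccc2)cc1OCc1ccccc1 | intermediate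
21 | (2S,3S)-1-[4-(benzyloxy)-2-hydroxyphenyl]-4-[4,6-bis(benzyloxy)-2-hydroxyphenyl]-2,3-bis(4-hydroxybenzyl)butane-1,4-dione | O=C(c1ccc(OCc2ccccc2)cc1O)[C@@H](Cc1ccc(O)cc1)[C@H](Cc1ccc(O)cc1)C(=O)c1c(O)cc(OCc2ccccc2)cc1OCc1ccccc1 | intermediate (substrate of the key step)
22 | first quinone methide: 21 with the benzyl group next to the 4-(benzyloxy)-2-hydroxybenzoyl group oxidised to a (4-oxocyclohexa-2,5-dien-1-ylidene)methyl group, both stereocentres spatially as in 21 | O=C(c1ccc(OCc2ccccc2)cc1O)[C@@H](C=C1C=CC(=O)C=C1)[C@H](Cc1ccc(O)cc1)C(=O)c1c(O)cc(OCc2ccccc2)cc1OCc1ccccc1 | intermediate (not isolated)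
23 | (2S,3R)-7-(benzyloxy)-3-{(2S)-1-[4,6-bis(benzyloxy)-2-hydroxyphenyl]-3-(4-hydroxyphenyl)-1-oxopropan-2-yl}-2-(4-hydroxyphenyl)chroman-4-one | O=C1c2ccc(OCc3ccccc3)cc2O[C@H](c2ccc(O)cc2)[C@H]1[C@H](Cc1ccc(O)cc1)C(=O)c1c(O)cc(OCc2ccccc2)cc1OCc1ccccc1 | intermediate (not isolated)
24 | second quinone methide: 23 with the remaining 4-hydroxybenzyl group oxidised to a (4-oxocyclohexa-2,5-dien-1-ylidene)methyl group, stereocentres spatially as in 23 | O=C1c2ccc(OCc3ccccc3)cc2O[C@H](c2ccc(O)cc2)[C@H]1[C@H](C=C1C=CC(=O)C=C1)C(=O)c1c(O)cc(OCc2ccccc2)cc1OCc1ccccc1 | intermediate (not isolated)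
25 | (2S,3R)-7-(benzyloxy)-3-[(2S,3R)-5,7-bis(benzyloxy)-2-(4-hydroxyphenyl)-4-oxochroman-3-yl]-2-(4-hydroxyphenyl)chroman-4-one, the 7,5'',7''-tri-O-benzyl ether of the target | O=C1c2ccc(OCc3ccccc3)cc2O[C@H](c2ccc(O)cc2)[C@H]1[C@H]1C(=O)c2c(OCc3ccccc3)cc(OCc3ccccc3)cc2O[C@@H]1c1ccc(O)cc1 | intermediate (product of the key step)
26 | (2S,3R)-3-[(2S,3R)-5,7-dihydroxy-2-(4-hydroxyphenyl)-4-oxochroman-3-yl]-7-hydroxy-2-(4-hydroxyphenyl)chroman-4-one, (2S,3R,2''S,3''R) | O=C1c2ccc(O)cc2O[C@H](c2ccc(O)cc2)[C@H]1[C@H]1C(=O)c2c(O)cc(O)cc2O[C@@H]1c1ccc(O)cc1 | target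

## Step count and least certain steps

Total step count: 13. Longest linear sequence: 11 (steps 1–5, 7, 8, 10–13).

**Step 12 (key step).**
- What may go wrong: a further hydride abstraction at the C2–H of a flavanone already formed (dehydrogenation towards a flavone); tautomerisation of a quinone methide to the chalcone, which destroys C3 or C3''; incomplete facial selectivity in ring closure; interception of the quinone methide by adventitious water. All of these arise because the oxidant and the sensitive cyclised product share one flask.
- Fallback, from 21 back to 25: oxidation and ring closure are separated. 21 is treated with DDQ in MeOH/CH2Cl2 at 0 °C, where the solvent captures each quinone methide at once. This should give (2R,3R)-backbone bis(benzylic methyl ether) F1, as a mixture at the two methoxy-bearing carbons. After removal of the oxidant, a Brønsted acid such as diphenyl phosphate in CH2Cl2 over molecular sieves regenerates the quinone methides by loss of methanol and closes both rings to 25 under equilibrating, non-oxidising conditions. A chiral BINOL-derived phosphoric acid could be substituted to reinforce the facial preference.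

**Step 11.**
- What may go wrong: loss of the para benzyl ethers by over-dealkylation; alkylation of the freed phenol rings by the chloromethyl ether released from the acetals; Lewis-acid-induced epimerisation α to the ketones.
- Fallback, from 20 back to 21: the two deprotections are done separately with reagents of orthogonal selectivity. Catalytic HCl in MeOH/THF at 40 °C removes only the acetals and gives bis-phenol penta-benzyl ether F2. MgBr2·OEt2 in toluene/Et2O then cleaves only the ketone-ortho benzyl ethers through a magnesium chelate, giving 21.

**Step 10.**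
- What may go wrong: deprotonation α to the hindered ketone by the Grignard reagent, with epimerisation at the future C3''; slow addition to the doubly branched amide.
- Fallback, from 15 back to 20: acid 15 is converted with EtSH, EDC·HCl and catalytic DMAP into S-ethyl thioester F3. Grignard reagent 19 is transmetalated with ZnCl2 to arylzinc chloride F4. A Fukuyama coupling with PdCl2(PPh3)2 as precatalyst (divalent palladium, reduced in the flask to the zerovalent state) joins them to 20 under non-basic conditions.

**Step 7.**
- What may go wrong: enolisation of the newly formed ketone by unreacted aryllithium; benzylic metalation within 14 on warming; a second addition.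
- Fallback, from 11 back to 15: anhydride 11 is opened with N,O-dimethylhydroxylamine to half-amide acid F5. Its lithium carboxylate (one equivalent of LiN(SiMe3)2) is then treated with aryllithium 14 at −78 °C. The ketone is released from the stable chelate only on work-up, so it never meets the organolithium.

**Step 3.**
- What may go wrong: incomplete conversion in the oxidative dimerisation; competing α-oxygenation of the enolate by the oxidant; partial heterochiral coupling that lowers the diastereomeric purity.
- Fallback, from 3 back to 10: control by the auxiliary is replaced by resolution. The dianion of acid 3 (two equivalents of lithium diisopropylamide) is coupled with I2, a reaction type known to favour the threo diacid. This gives 10 as the racemate with its (2R,3R)-enantiomer F6. Crystallisation with an enantiopure amine, for example 1-phenylethylamine of whichever hand gives the less soluble salt of the S,S acid, would give bis-ammonium salt F7. Acidification returns 10.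

## Further compounds

F1 | step 12 | 1-[4-(benzyloxy)-2-hydroxyphenyl]-4-[4,6-bis(benzyloxy)-2-hydroxyphenyl]-2,3-bis[(4-hydroxyphenyl)(methoxy)methyl]butane-1,4-dione, backbone centres spatially as in 21, methoxy-bearing carbons unspecified | O=C(c1ccc(OCc2ccccc2)cc1O)[C@@H](C(OC)c1ccc(O)cc1)[C@H](C(OC)c1ccc(O)cc1)C(=O)c1c(O)cc(OCc2ccccc2)cc1OCc1ccccc1
F2 | step 11 | (2S,3S)-1-[2,4-bis(benzyloxy)phenyl]-2,3-bis(4-hydroxybenzyl)-4-[2,4,6-tris(benzyloxy)phenyl]butane-1,4-dione | O=C(c1ccc(OCc2ccccc2)cc1OCc1ccccc1)[C@@H](Cc1ccc(O)cc1)[C@H](Cc1ccc(O)cc1)C(=O)c1c(OCc2ccccc2)cc(OCc2ccccc2)cc1OCc1ccccc1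
F3 | step 10 | S-ethyl (2S,3S)-2,3-bis[4-(methoxymethoxy)benzyl]-4-oxo-4-[2,4,6-tris(benzyloxy)phenyl]butanethioate | CCSC(=O)[C@@H](Cc1ccc(OCOC)cc1)[C@H](Cc1ccc(OCOC)cc1)C(=O)c1c(OCc2ccccc2)cc(OCc2ccccc2)cc1OCc1ccccc1
F4 | step 10 | [2,4-bis(benzyloxy)phenyl]zinc chloride | Cl[Zn]c1ccc(OCc2ccccc2)cc1OCc1ccccc1
F5 | step 7 | (2S,3S)-4-[methoxy(methyl)amino]-2,3-bis[4-(methoxymethoxy)benzyl]-4-oxobutanoic acid | CON(C)C(=O)[C@@H](Cc1ccc(OCOC)cc1)[C@H](Cc1ccc(OCOC)cc1)C(=O)O
F6 | step 3 | (2R,3R)-2,3-bis[4-(methoxymethoxy)benzyl]butanedioic acid, the enantiomer formed with 10 as the racemate | OC(=O)[C@H](Cc1ccc(OCOC)cc1)[C@@H](Cc1ccc(OCOC)cc1)C(=O)O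
F7 | step 3 | bis(1-phenylethylammonium) salt of 10, written as acid plus two amines (the structure does not show the hand of the enantiopure amine) | OC(=O)[C@@H](Cc1ccc(OCOC)cc1)[C@H](Cc1ccc(OCOC)cc1)C(=O)O.CC(N)c1ccccc1.CC(N)c1ccccc1
A1 | alternative 1 | (2S,2''S)-7,5'',7''-tris(methoxymethoxy)-2,2''-bis[4-(methoxymethoxy)phenyl]-2H,2''H-4,4''-bichromene | COCOc1ccc(cc1)[C@@H]1C=C(c2ccc(OCOC)cc2O1)C1=C[C@@H](c2ccc(OCOC)cc2)Oc2cc(OCOC)cc(OCOC)c12
A2 | alternative 1 | cis-fused cyclobutene from A1, with the C3–C3'' bond and a C4=C4'' alkene, penta(methoxymethyl) ether | COCOc1ccc(cc1)[C@@H]1[C@@H]2[C@@H]3[C@@H](c4ccc(OCOC)cc4)Oc4cc(OCOC)cc(OCOC)c4C3=C2c2ccc(OCOC)cc2O1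
A3 | alternative 2 | 2-diazo-2-(5,7-dimethoxy-4-oxo-4H-chromen-3-yl)-1-{4-methoxy-2-[(4-methoxybenzyl)oxy]phenyl}ethan-1-one | COc1ccc(COc2cc(OC)ccc2C(=O)C(=[N+]=[N-])c2coc3cc(OC)cc(OC)c3c2=O)cc1
A4 | alternative 2 | (2S,3R)-3-(5,7-dimethoxy-4-oxo-4H-chromen-3-yl)-7-methoxy-2-(4-methoxyphenyl)chroman-4-one | O=C1c2ccc(OC)cc2O[C@H](c2ccc(OC)cc2)[C@H]1c1coc2cc(OC)cc(OC)c2c1=O
A5 | alternative 3 | 7-(benzyloxy)-3-[5,7-bis(benzyloxy)-4-oxo-4H-chromen-3-yl]-4H-chromen-4-one | O=c1c(-c2coc3cc(OCc4ccccc4)cc(OCc4ccccc4)c3c2=O)coc2cc(OCc3ccccc3)ccc12
A6 | alternative 3 | [4-(benzyloxy)phenyl]boronic acid | OB(O)c1ccc(OCc2ccccc2)cc1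
A7 | alternative 3 | penta-O-benzyl ether of 26, (2S,3R,2''S,3''R) | O=C1c2ccc(OCc3ccccc3)cc2O[C@H](c2ccc(OCc3ccccc3)cc2)[C@H]1[C@H]1C(=O)c2c(OCc3ccccc3)cc(OCc3ccccc3)cc2O[C@@H]1c1ccc(OCc2ccccc2)cc1
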